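The earlier runs and the new flask are calculated with made-up constants, noise included.

If each reagent took one substrate and stopped, equal charges would simply run down together; two chemists dispute this flask on that point.

the same everywhere: substrate 0.50 M (in portions, 3)

| charge | reagent | remark | time |
|---|---|---|---|
| zeta | 0.50 M | the very flask that is asked about, followed so far; portions every 2.5 h |  |
| flask | 0.500 M | the portions of substrate follow each other after 2.5 h, the first at the start | 15 d |

zeta run (percent of the substrate charged)

| time / d | substrate / % | first product / % |
|---|---|---|
| 0.208 | 55.2 | 8.9 |
| 0.625 | 61.0 | 16.9 |
| 1.04 | 47.6 | 17.4 |
| 1.67 | 42.2 | 18.2 |
| 2.50 | 39.9 | 17.1 |
| 3.00 | 38.5 | 16.5 |

(scatter of a reading: 1 percentage point)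

- reactions considered so far: substrate + reagent -> first product; substrate + reagent -> other mono adduct; reagent + first product -> double product; reagent + other mono adduct -> double product
- the reaction counts as stopped when no species that holds the substrate changes by six tenths of a point or more over the second half of the time

- why nothing more happens at 15 d, or that something still does (all of the substrate has reacted / it is still moving / the reagent has run out first / forward and back rates have come level)
- share of the substrate used up at 15 d
- first product at 15 d, in percent of the substrate charged
- double product at 15 d, in percent of the substrate charged
- other mono adduct at 15 d, in percent of the substrate charged

The first chemist holds that one-to-one view and expects substrate to keep creeping down towards full use. She cites 0.208 d, with two of the 3 portions in: of what the substrate had lost by then, 77.6 % stands as first product. The second chemist cites 3.00 d: substrate has lost 61.5 %, yet first product reads 16.5 %, so 45 percentage points sits elsewhere, and she reads a second addition taking reagent.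

What separates them is the reagent budget, the charged reagent in percent of the substrate charged: here 100 %. Each substrate reacted costs one reagent and each double product one more, so once reagent is gone, substrate used plus double product equals the budget. Turning the full charge into double product costs 200 %. That is the crossing: with these reactions, reagent is the limiting reagent below it and substrate above it, and this flask sits below it.

My reckoning: substrate fell 1.4 points over the last interval, against a scatter of 1 point per reading, so I treat the reagent left at 3.00 d as negligible. That gives double product 38.5 % and other mono adduct 6.50 %.

The forecast sides with the second chemist: the reagent has run out first, 64.5 % used, first product 16 %, double product 36 %, other mono adduct 12.5 %, with the ground “First product sits near its plateau”. Its other mono adduct is higher than mine.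

In the flask the reagent has run out first, with 61.1 % used, first product 17.4 %, double product 38.9 %, other mono adduct 4.77 % and reagent left 0 %. Used plus double product makes 100 %, equal to the budget, which is the second chemist's case; the forecast parts from the flask on the other mono adduct, 7.7 points too high. The first chemist keeps the opening: in this flask at 0.208 d double product stood at 3.01 %, less than first product at 7.47 % plus other mono adduct at 2.55 %.

    substrate + reagent → first product (k = 0.0930 /M/h)
    substrate + reagent → other mono adduct (k = 0.0350 /M/h)
    reagent + first product → double product (k = 0.250 /M/h)
    reagent + other mono adduct → double product (k = 0.360 /M/h)

Raise the reagent to 1.2 M, the rest held: the budget becomes 240 %, above the crossing. So substrate should run out first, and 16.7 % of that neighbour flask's reagent charge should stay over. That neighbour flask gives >99.9 % used, double product >99.9 %, and reagent left 17 %.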